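## Analysis of the target

The target is a flavan: a chroman in which ring A is fused to a pyran ring (O1, C2, C3, C4, C4a, C8a) and a 3,5-dimethoxyphenyl group (ring B) sits on C2. Ring A carries free hydroxyls at C5 and C7, a prenyl group between them at C6, and hydrogen at C8. C2 is the only stereocentre and is R (from the SMILES: O1 > ring B carbon > C3 > H). It is benzylic and oxygen-bearing and is flanked by two plain methylene groups (C3, C4), so no neighbouring function can relay or correct its configuration.

The sensitive groups are:
- the prenyl alkene, which closes onto either flanking phenol under acid to give a dimethylchroman and rules out hydrogenation and hydrogenolysis;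
- the very electron-rich ring A;
- the benzylic C2–O1 ether;
- the two methyl ethers of ring B, which must stay while the ring A oxygens end up free.

The difficulty is therefore twofold. An isolated benzylic ether stereocentre has to be set with no functional group left at C3 or C4. The ring A protecting groups must also come off without acid, hydrogen or ether-cleaving Lewis acids.

The strategy rests on one feature. O1, C8a and C4a of ring A, together with C2 as an oxocarbenium carbon, form a cationic 2-oxadiene (C4a=C8a–O1=C2), which leaves C3–C4 as a two-carbon alkene partner. The phenol that supplies ring A is symmetric about the axis through C6 and C8a, so its two ortho carbons are identical and the ring closure has no regiochemical question.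

## Retrosynthetic reasoning

**17 to 16.** The two O–Si bonds on ring A are cut last. Silyl ethers were chosen for C5–O and C7–O because they come off with fluoride under buffered, non-acidic conditions. Alkoxymethyl ethers would permit directed metalation on ring A, but they are formaldehyde acetals: they would give the acid of the key step two further ionisable sites, and their removal needs acid beside the prenyl group.

**16 to 15.** A C4–H bond is replaced by a C4–S bond. The sulfur is the remnant of the two-carbon partner. It sits on a benzylic carbon, so it can be removed by a radical chain that touches neither the prenyl alkene nor C2. This makes the partner an electron-rich, regiochemically unambiguous alkene instead of ethylene.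

**15 to 11 and 12.** The bonds C2–C3 and C4–C4a are cut. This is the only disconnection that takes the pyran ring apart into a phenol-derived piece and a two-carbon piece while creating C2 in the same event. Ionisation of the mixed acetal 11 should give the O-aryl oxocarbenium ion 13. The vinyl sulfide 12 should add through its CH2 terminus to give the thionium ion 14, and ring A should close onto it. The forward reaction must select one face of 13 (through a chiral counteranion) and must be faster than any intermolecular attack on 13. Cutting O1–C2 instead would need a preformed carbinol stereocentre and an ortho-alkylated phenol; that is kept as the fallback.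

**11 to 7 and 10.** The acetal C–O(aryl) bond is cut. The phenol 7 is O-alkylated by the α-chloro ether 10, which comes from the dimethyl acetal 9 of aldehyde 8. This is the reliable way to an aryl methyl mixed acetal and keeps the acid-labile function in a basic medium.

**7 to 5.** The C–O bond para to the prenyl group is cut. Silyl ethers cannot direct a metalation, and a 1,3,5-trioxygenated benzene would require telling the para oxygen from the two ortho ones. The third oxygen is therefore introduced last, by sterically governed C–H borylation of 5 (through boronate 6) and oxidation. The only ring C–H of 5 without an ortho substituent is the one needed, so the differentiation is automatic.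

**5 to 2 and 3.** The aryl–CH2 bond is cut. The aryl iodide 2 is converted into the arylmagnesium reagent 4, which is coupled with prenyl bromide 3 at the unhindered allyl terminus.

**2 to 1.** The two O–Si bonds are cut, giving commercial 2-iodoresorcinol 1.

## Alternatives that were turned down

**Alternative 1:** Ring A is built last by a Danheiser benzannulation on a preformed, enantioenriched dihydropyran. The bonds C5–C6, C7–C8 and C4a–C5 are cut, and C8–C8a arises from the Wolff shift.
- Forward key step: irradiation of the diazoketone A2 gives a vinylketene by Wolff rearrangement. It adds the siloxyalkyne A3 in a [2+2] sense, the cyclobutenone opens, and a six-electron electrocyclisation with tautomerisation gives the phenol A1.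
- For: every ring A substituent is fixed by the connectivity of the partners. The two ring A oxygens emerge differentiated. C2 is set beforehand on a simple heterocycle and is not touched by the key step. Only a desilylation remains.
- Against: A2 needs an enantioenriched 2-aryl-dihydropyran-6-carboxylic acid derivative and a diazo transfer, which is a long linear sequence. A3 is a hydrolytically fragile ynol silyl ether whose CH2 group lies between an alkyne and an alkene and is prone to isomerisation. The cascade delivers a free phenol beside the prenyl group at elevated temperature.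
- Comparison: this route is stronger in stereochemical security, because its stereocentre rests on established chemistry. The chosen route instead takes ring A from a cheap aromatic compound, is convergent and much shorter, and concentrates its risk in one step that has a known-chemistry fallback.

**Alternative 2:** O1–C2 and C3–C4 are cut, with an extra formyl group on C3.
- Forward key step: a secondary amine of the diarylprolinol silyl ether class activates the enal A6 as an iminium ion. The phenol of the salicylaldehyde A5 adds in an oxa-Michael step, and the enamine closes by aldol condensation onto the aryl aldehyde to give the chromene aldehyde A4.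
- For: this domino reaction is an established, metal-free, enantioselective reaction class. A6 is two carbons away from aldehyde 8. The pyran ring forms in one step.
- Against: A4 carries two surplus functions. The formyl group has to be removed by a rhodium-mediated decarbonylation. The styrenic C3=C4 bond has to be saturated in the presence of the prenyl alkene. A5 is a benzaldehyde flanked on both sides by oxygen substituents, the substitution pattern that is least favourable for the aldol closure. A 2-aryl-2H-chromene can lose its configuration by reversible oxa-Michael addition or electrocyclic ring opening. The alkoxymethyl ethers need acid at the end.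
- Comparison: this route is stronger in the precedent of its asymmetric step. The chosen route instead gives a product whose only surplus group is a benzylic C–S bond, removed under neutral radical conditions, with C3–C4 already saturated. Two steps follow its key step, against three or four here.

**Alternative 3:** C8a–O1 and C4a–C4 are cut.
- Forward key step: fluoride generates the alkoxy-substituted aryne from the silyl triflate A8. The alkoxide of the chloro alcohol A9 adds at C8a, the aryne carbon remote from the C5 oxygen. The aryl anion at C4a displaces the primary chloride to give the protected flavan A7.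
- For: the stereocentre of A9 comes from a standard asymmetric ketone reduction and is not involved in the key step, since neither bond to C2 is made or broken. A7 has no surplus group, so only deprotection follows.
- Against: A8 is a hexasubstituted benzene whose regiocontrolled assembly costs several steps beyond the ring A phenol itself. The aryl anion must alkylate an unactivated chloride faster than it is protonated, which is the usual fate of such anions. The alkoxide of A9 can close to an oxetane or eliminate. Acidic cleavage of the alkoxymethyl ethers beside the prenyl group remains.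
- Comparison: this route is stronger in stereochemical certainty and in the number of steps after the key step. The chosen route instead needs only the symmetric phenol 7, whose ortho carbons are equivalent, and closes the ring by a cation–arene reaction that is intrinsically fast for this electron-rich ring.

Key step: step 6

Assumption: the sense of induction of the confined acid in step 6 cannot be predicted from a model. The (S,S) antipode is written, and the (R,R) antipode is to be used if a first run shows the 2S series. "IDPi acid" means the imidodiphosphorimidate Brønsted acid built from two (S)-3,3'-diaryl-BINOL units with N-triflyl groups on phosphorus.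

## Route

Step 1
Reactants: 1 2-iodobenzene-1,3-diol (2-iodoresorcinol)
Product: 2 2-iodo-1,3-bis(triisopropylsilyloxy)benzene
Conditions: TIPSCl (2.4 equiv), imidazole (5 equiv), DMF, 40 °C
Reagents that add atoms: chlorotriisopropylsilane, CC(C)[Si](Cl)(C(C)C)C(C)C
Why: Standard silylation of phenols; the triisopropylsilyl ethers are chosen because they resist organomagnesium reagents, mild base and strong anhydrous acid, and fall to fluoride at the end.

Step 2
Reactants: 2 2-iodo-1,3-bis(triisopropylsilyloxy)benzene; 3 prenyl bromide (1-bromo-3-methylbut-2-ene)
Product: 5 2-(3-methylbut-2-enyl)-1,3-bis(triisopropylsilyloxy)benzene, via arylmagnesium chloride 4 (not isolated)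
Conditions: i-PrMgCl·LiCl (1.1 equiv), THF, −20 °C; then CuI (10 mol%), 3 (1.3 equiv), −20 °C to rt
Reagents that add atoms: isopropylmagnesium chloride–lithium chloride, CC(C)[Mg]Cl.[Li+].[Cl-] (magnesium and chloride of intermediate 4 only)
Why: Iodine–magnesium exchange is fast for an aryl iodide flanked by two oxygen substituents, and the arylmagnesium species does not undergo the O-to-C silyl shift typical of aryllithiums; copper-catalysed allylic substitution by the hindered aryl nucleophile should occur at the unhindered CH2 terminus of 3 (SN2 sense), not at the tertiary carbon.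

Step 3
Reactants: 5 2-(3-methylbut-2-enyl)-1,3-bis(triisopropylsilyloxy)benzene
Product: 7 4-(3-methylbut-2-enyl)-3,5-bis(triisopropylsilyloxy)phenol, via aryl pinacol boronate 6 (not isolated)
Conditions: [Ir(OMe)(cod)]2 (1.5 mol%), 4,4'-di-tert-butyl-2,2'-bipyridine (3 mol%), B2pin2 (1.0 equiv), hexane, 60 °C; then NaBO3·4H2O, THF/H2O, rt
Reagents that add atoms: bis(pinacolato)diboron, CC1(C)OB(B2OC(C)(C)C(C)(C)O2)OC1(C)C (boryl group of intermediate 6 only); sodium perborate, [Na+].[O-]OB=O (phenol oxygen of 7)
Why: Iridium-catalysed aromatic C–H borylation is sterically governed, and the only ring C–H of 5 without an ortho substituent is the one meta to both silyloxy groups and para to the prenyl group; perborate oxidises the C–B bond to C–OH at the same carbon and should leave the trisubstituted alkene alone.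

Step 4
Reactants: 8 3,5-dimethoxybenzaldehyde
Product: 9 1-(dimethoxymethyl)-3,5-dimethoxybenzene
Conditions: HC(OMe)3, p-TsOH·H2O (cat.), MeOH, rt
Reagents that add atoms: trimethyl orthoformate, COC(OC)OC; methanol, CO
Why: Routine acid-catalysed acetalisation driven by the orthoformate as water scavenger.

Step 5
Reactants: 9 1-(dimethoxymethyl)-3,5-dimethoxybenzene; 7 4-(3-methylbut-2-enyl)-3,5-bis(triisopropylsilyloxy)phenol
Product: 11 5-[(3,5-dimethoxyphenyl)(methoxy)methoxy]-2-(3-methylbut-2-enyl)-1,3-bis(triisopropylsilyloxy)benzene (racemic at the acetal carbon), via α-chloro ether 10 (not isolated)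
Conditions: AcCl (1.1 equiv), SOCl2 (cat.), CH2Cl2, rt, evaporate; then 7, i-Pr2NEt, CH2Cl2, 0 °C to rt
Reagents that add atoms: acetyl chloride, CC(Cl)=O (chlorine of intermediate 10 only)
Why: Acetal–acyl chloride exchange gives the α-chloro ether, which O-alkylates the phenol in the same way as a chloromethyl ether does in a methoxymethylation (Williamson-type alkylation with an SN1-active halide); the basic medium preserves the acid-labile mixed acetal, and the new stereocentre is racemic and is erased on ionisation in step 6.

Step 6
Reactants: 11 5-[(3,5-dimethoxyphenyl)(methoxy)methoxy]-2-(3-methylbut-2-enyl)-1,3-bis(triisopropylsilyloxy)benzene; 12 phenyl vinyl sulfide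
Product: 15 (2R,4R)-2-(3,5-dimethoxyphenyl)-6-(3-methylbut-2-enyl)-4-(phenylsulfanyl)-5,7-bis(triisopropylsilyloxy)chroman (2,4-cis), via oxocarbenium ion 13 (not isolated), via thionium ion 14 (not isolated)
Conditions: 12 (3 equiv, added slowly), (S,S)-IDPi acid (5 mol%), 5 Å MS, toluene (0.05 M), −60 °C
Reagents that add atoms: none
Why: Proposed new method: the acid should protonate the methoxy oxygen of 11 (the more basic acetal oxygen), methanol leaves and is held by the sieves, and the O-aryl oxocarbenium ion 13 remains as a contact ion pair with the chiral imidodiphosphorimidate anion; 12 adds through its CH2 carbon to C2 to give thionium ion 14, the ortho carbon of ring A attacks the thionium carbon, and loss of the ring proton returns the acid. The closest known reaction type is the racemic, Lewis acid promoted oxa-Povarov reaction of aryl methyl mixed acetals with alkenes; confined acids of this class are known to control additions to other oxocarbenium ions, and chiral phosphoric acids control the nitrogen analogue (Povarov reaction). The pyran ring closes by a 6-exo-trig cation–arene (Friedel–Crafts) cyclisation onto the C=S+ carbon, so the overall event is a stepwise inverse-demand [4+2] annulation. C2 is set in the first C–C bond formation by the chiral anion, which should shield one face of the planar (E)-oxocarbenium ion inside its pocket; C4 is set in the ring closure under substrate control through a chair-like transition state with the C2 aryl group equatorial, expected to place the sulfide cis, and its configuration is without consequence because step 7 deletes it. The step needs ionisation at the benzylic acetal only (no other acetal is present, which is why ring A carries silyl and not alkoxymethyl ethers), capture of 13 by 12 and not by the prenyl alkene or by ring A of a second molecule (12 in excess, high dilution, and both competitors flanked by bulky silyloxy groups), and one regiochemistry of closure (the two ortho carbons of ring A are equivalent by symmetry and each is activated by three oxygens).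

Step 7
Reactants: 15 (2R,4R)-2-(3,5-dimethoxyphenyl)-6-(3-methylbut-2-enyl)-4-(phenylsulfanyl)-5,7-bis(triisopropylsilyloxy)chroman
Product: 16 (2R)-2-(3,5-dimethoxyphenyl)-6-(3-methylbut-2-enyl)-5,7-bis(triisopropylsilyloxy)chroman
Conditions: Bu3SnH (1.5 equiv), AIBN (cat.), toluene, 90 °C
Reagents that add atoms: none
Why: Radical chain desulfurisation: the stannyl radical attacks sulfur and the weaker, benzylic C4–S bond breaks to give a ring A stabilised radical that takes hydrogen from the tin hydride; the trisubstituted alkene, the silyl ethers and C2 are not involved, and any C4 epimer of 15 converges on the same product.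

Step 8
Reactants: 16 (2R)-2-(3,5-dimethoxyphenyl)-6-(3-methylbut-2-enyl)-5,7-bis(triisopropylsilyloxy)chroman
Product: 17 (2R)-2-(3,5-dimethoxyphenyl)-6-(3-methylbut-2-enyl)chroman-5,7-diol (target)
Conditions: TBAF (2.5 equiv), AcOH (2.5 equiv), THF, 0 °C, under argon
Reagents that add atoms: none
Why: Fluoride cleaves aryl silyl ethers rapidly; the acetic acid buffer keeps the electron-rich diphenol from standing as a phenoxide, and no acid strong enough to cyclise the prenyl group onto a neighbouring hydroxyl is present.

## Compound list

1 | 2-iodobenzene-1,3-diol | Oc1cccc(O)c1I | starting material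
2 | 2-iodo-1,3-bis(triisopropylsilyloxy)benzene | CC(C)[Si](Oc1cccc(O[Si](C(C)C)(C(C)C)C(C)C)c1I)(C(C)C)C(C)C | intermediate
3 | prenyl bromide (1-bromo-3-methylbut-2-ene) | CC(C)=CCBr | starting material
4 | [2,6-bis(triisopropylsilyloxy)phenyl]magnesium chloride | CC(C)[Si](Oc1cccc(O[Si](C(C)C)(C(C)C)C(C)C)c1[Mg]Cl)(C(C)C)C(C)C | intermediate
5 | 2-(3-methylbut-2-enyl)-1,3-bis(triisopropylsilyloxy)benzene | CC(C)=CCc1c(O[Si](C(C)C)(C(C)C)C(C)C)cccc1O[Si](C(C)C)(C(C)C)C(C)C | intermediate
6 | 2-[4-(3-methylbut-2-enyl)-3,5-bis(triisopropylsilyloxy)phenyl]-4,4,5,5-tetramethyl-1,3,2-dioxaborolane | CC(C)=CCc1c(O[Si](C(C)C)(C(C)C)C(C)C)cc(B2OC(C)(C)C(C)(C)O2)cc1O[Si](C(C)C)(C(C)C)C(C)C | intermediate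
7 | 4-(3-methylbut-2-enyl)-3,5-bis(triisopropylsilyloxy)phenol | CC(C)=CCc1c(O[Si](C(C)C)(C(C)C)C(C)C)cc(O)cc1O[Si](C(C)C)(C(C)C)C(C)C | intermediate
8 | 3,5-dimethoxybenzaldehyde | COc1cc(OC)cc(C=O)c1 | starting material
9 | 1-(dimethoxymethyl)-3,5-dimethoxybenzene | COc1cc(OC)cc(C(OC)OC)c1 | intermediate
10 | 1-[chloro(methoxy)methyl]-3,5-dimethoxybenzene (racemic) | COc1cc(OC)cc(C(Cl)OC)c1 | intermediate
11 | 5-[(3,5-dimethoxyphenyl)(methoxy)methoxy]-2-(3-methylbut-2-enyl)-1,3-bis(triisopropylsilyloxy)benzene (racemic) | COC(Oc1cc(O[Si](C(C)C)(C(C)C)C(C)C)c(CC=C(C)C)c(O[Si](C(C)C)(C(C)C)C(C)C)c1)c1cc(OC)cc(OC)c1 | intermediate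
12 | phenyl vinyl sulfide | C=CSc1ccccc1 | starting material
13 | (E)-[(3,5-dimethoxyphenyl)methylidene][4-(3-methylbut-2-enyl)-3,5-bis(triisopropylsilyloxy)phenyl]oxonium, cation of the ion pair with the chiral anion | COc1cc(OC)cc(/C=[O+]/c2cc(O[Si](C(C)C)(C(C)C)C(C)C)c(CC=C(C)C)c(O[Si](C(C)C)(C(C)C)C(C)C)c2)c1 | intermediate
14 | [(3R)-3-(3,5-dimethoxyphenyl)-3-[4-(3-methylbut-2-enyl)-3,5-bis(triisopropylsilyloxy)phenoxy]propylidene](phenyl)sulfonium | COc1cc(OC)cc([C@@H](CC=[S+]c2ccccc2)Oc2cc(O[Si](C(C)C)(C(C)C)C(C)C)c(CC=C(C)C)c(O[Si](C(C)C)(C(C)C)C(C)C)c2)c1 | intermediate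
15 | (2R,4R)-2-(3,5-dimethoxyphenyl)-6-(3-methylbut-2-enyl)-4-(phenylsulfanyl)-5,7-bis(triisopropylsilyloxy)chroman | COc1cc(OC)cc([C@H]2C[C@@H](Sc4ccccc4)c3c(O[Si](C(C)C)(C(C)C)C(C)C)c(CC=C(C)C)c(O[Si](C(C)C)(C(C)C)C(C)C)cc3O2)c1 | intermediate
16 | (2R)-2-(3,5-dimethoxyphenyl)-6-(3-methylbut-2-enyl)-5,7-bis(triisopropylsilyloxy)chroman | COc1cc(OC)cc([C@H]2CCc3c(O[Si](C(C)C)(C(C)C)C(C)C)c(CC=C(C)C)c(O[Si](C(C)C)(C(C)C)C(C)C)cc3O2)c1 | intermediate
17 | (2R)-2-(3,5-dimethoxyphenyl)-6-(3-methylbut-2-enyl)chroman-5,7-diol | COc1cc(OC)cc([C@H]2CCc3c(cc(O)c(CC=C(C)C)c3O)O2)c1 | target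

## Step count and least certain steps

Total step count: 8. Longest linear sequence: 7 steps (steps 1, 2, 3, 5, 6, 7, 8); step 4 is a one-step side branch.

**Step 6 (key step, proposed new method).** Several things can go wrong.
- Enantioface selection by the counteranion may be poor or in the wrong sense. The target has no second stereocentre through which this could be corrected later.
- The acetal may ionise with loss of the phenol instead of the methoxy group, which leads to unselective recombination.
- The acid may start oligomerisation of the vinyl sulfide.
- The cation may be captured by the prenyl alkene or by ring A of a second molecule.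

The fallback uses known chemistry throughout, sets out from 7 and rejoins the route at 16. Phenol 7 would be ortho-formylated (MgCl2, Et3N, paraformaldehyde, THF, reflux) to 2-hydroxy-5-(3-methylbut-2-enyl)-4,6-bis(triisopropylsilyloxy)benzaldehyde F1. The stabilised ylide 1-(3,5-dimethoxyphenyl)-2-(triphenyl-λ5-phosphanylidene)ethanone F2 would be prepared from the corresponding phenacyl bromide and PPh3. Wittig olefination of F1 with it in toluene at 90 °C would give (E)-1-(3,5-dimethoxyphenyl)-3-[2-hydroxy-5-(3-methylbut-2-enyl)-4,6-bis(triisopropylsilyloxy)phenyl]prop-2-en-1-one F3. Conjugate reduction with [(Ph3P)CuH]6 and PhSiH3 would saturate only the enone double bond and give 1-(3,5-dimethoxyphenyl)-3-[2-hydroxy-5-(3-methylbut-2-enyl)-4,6-bis(triisopropylsilyloxy)phenyl]propan-1-one F4. Noyori transfer hydrogenation with RuCl(p-cymene)[(S,S)-TsDPEN] in HCO2H/Et3N would give (1S)-1-(3,5-dimethoxyphenyl)-3-[2-hydroxy-5-(3-methylbut-2-enyl)-4,6-bis(triisopropylsilyloxy)phenyl]propan-1-ol F5. An intramolecular Mitsunobu etherification (PPh3, DIAD, THF, 0 °C) would then close the pyran ring with inversion at the carbinol carbon and deliver 16. Steps 5 to 7 are bypassed.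

**Step 3.** The iridium catalyst with the boron hydride formed in the reaction may isomerise or hydroborate the prenyl alkene, or the alkene may be oxidised during the oxidative work-up. The fallback reverses the order of events; it sets out from 2 and rejoins at 7. Iodide 2 would be borylated under the same iridium conditions while no alkene is present, giving 2-[4-iodo-3,5-bis(triisopropylsilyloxy)phenyl]-4,4,5,5-tetramethyl-1,3,2-dioxaborolane F6. This would be oxidised in the same flask to 4-iodo-3,5-bis(triisopropylsilyloxy)phenol F7. Deprotonation with MeMgCl, iodine–magnesium exchange with i-PrMgCl·LiCl and CuI-catalysed coupling with 3 would then give 7.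

**Step 2.** Substitution may occur at the tertiary allyl terminus (SN2' sense) and give the reverse-prenyl isomer, or silyl migration from oxygen to carbon may occur in the arylmetal species. The fallback sets out from 2 and rejoins at 5 with no new compound. It is a Stille cross-coupling of 2 with tributyl(3-methylbut-2-enyl)stannane under Pd(PPh3)4 (a complex of zerovalent palladium) in DMF at 80 °C, which replaces the polar organometallic substitution by a transmetalation–reductive elimination pathway.

**Step 7.** The radical chain may propagate sluggishly at the hindered C4–S bond next to a silyloxy group, stannyl radicals may add reversibly to the prenyl alkene, and tin residues may be carried into the last step. The fallback sets out from 15 and rejoins at 16 with no new compound. It is hydrogenolysis of the C–S bonds on Ni2B generated from NiCl2·6H2O and NaBH4 in MeOH/THF at 0 °C, a surface reduction in place of a radical chain. It must be stopped before the trisubstituted alkene starts to be reduced.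

## Further compounds

F1 | step 6 | 2-hydroxy-5-(3-methylbut-2-enyl)-4,6-bis(triisopropylsilyloxy)benzaldehyde | O=Cc1c(O)cc(O[Si](C(C)C)(C(C)C)C(C)C)c(CC=C(C)C)c1O[Si](C(C)C)(C(C)C)C(C)C
F2 | step 6 | 1-(3,5-dimethoxyphenyl)-2-(triphenyl-λ5-phosphanylidene)ethanone | COc1cc(OC)cc(C(=O)C=P(c2ccccc2)(c2ccccc2)c2ccccc2)c1
F3 | step 6 | (E)-1-(3,5-dimethoxyphenyl)-3-[2-hydroxy-5-(3-methylbut-2-enyl)-4,6-bis(triisopropylsilyloxy)phenyl]prop-2-en-1-one | COc1cc(OC)cc(C(=O)/C=C/c2c(O)cc(O[Si](C(C)C)(C(C)C)C(C)C)c(CC=C(C)C)c2O[Si](C(C)C)(C(C)C)C(C)C)c1
F4 | step 6 | 1-(3,5-dimethoxyphenyl)-3-[2-hydroxy-5-(3-methylbut-2-enyl)-4,6-bis(triisopropylsilyloxy)phenyl]propan-1-one | COc1cc(OC)cc(C(=O)CCc2c(O)cc(O[Si](C(C)C)(C(C)C)C(C)C)c(CC=C(C)C)c2O[Si](C(C)C)(C(C)C)C(C)C)c1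
F5 | step 6 | (1S)-1-(3,5-dimethoxyphenyl)-3-[2-hydroxy-5-(3-methylbut-2-enyl)-4,6-bis(triisopropylsilyloxy)phenyl]propan-1-ol | COc1cc(OC)cc([C@@H](O)CCc2c(O)cc(O[Si](C(C)C)(C(C)C)C(C)C)c(CC=C(C)C)c2O[Si](C(C)C)(C(C)C)C(C)C)c1
F6 | step 3 | 2-[4-iodo-3,5-bis(triisopropylsilyloxy)phenyl]-4,4,5,5-tetramethyl-1,3,2-dioxaborolane | CC(C)[Si](Oc1cc(B2OC(C)(C)C(C)(C)O2)cc(O[Si](C(C)C)(C(C)C)C(C)C)c1I)(C(C)C)C(C)C
F7 | step 3 | 4-iodo-3,5-bis(triisopropylsilyloxy)phenol | CC(C)[Si](Oc1cc(O)cc(O[Si](C(C)C)(C(C)C)C(C)C)c1I)(C(C)C)C(C)C
F0 | step 2 | none | none
F0 | step 7 | none | none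
A1 | alternative 1 | (2R)-2-(3,5-dimethoxyphenyl)-6-(3-methylbut-2-enyl)-7-(triisopropylsilyloxy)chroman-5-ol | COc1cc(OC)cc([C@H]2CCc3c(O)c(CC=C(C)C)c(O[Si](C(C)C)(C(C)C)C(C)C)cc3O2)c1
A2 | alternative 1 | 2-diazo-1-[(2R)-2-(3,5-dimethoxyphenyl)-3,4-dihydro-2H-pyran-6-yl]ethanone | COc1cc(OC)cc([C@H]2CCC=C(C(=O)C=[N+]=[N-])O2)c1
A3 | alternative 1 | triisopropyl[(5-methylhex-4-en-1-yn-1-yl)oxy]silane | CC(C)=CCC#CO[Si](C(C)C)(C(C)C)C(C)C
A4 | alternative 2 | 2-(3,5-dimethoxyphenyl)-5,7-bis(methoxymethoxy)-6-(3-methylbut-2-enyl)-2H-chromene-3-carbaldehyde, C2 arranged as in the target | COc1cc(OC)cc([C@H]2C(C=O)=Cc3c(OCOC)c(CC=C(C)C)c(OCOC)cc3O2)c1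
A5 | alternative 2 | 2-hydroxy-4,6-bis(methoxymethoxy)-5-(3-methylbut-2-enyl)benzaldehyde | O=Cc1c(O)cc(OCOC)c(CC=C(C)C)c1OCOC
A6 | alternative 2 | (E)-3-(3,5-dimethoxyphenyl)prop-2-enal | COc1cc(OC)cc(/C=C/C=O)c1
A7 | alternative 3 | (2R)-2-(3,5-dimethoxyphenyl)-5,7-bis(methoxymethoxy)-6-(3-methylbut-2-enyl)chroman | COc1cc(OC)cc([C@H]2CCc3c(OCOC)c(CC=C(C)C)c(OCOC)cc3O2)c1
A8 | alternative 3 | 3,5-bis(methoxymethoxy)-4-(3-methylbut-2-enyl)-2-(trimethylsilyl)phenyl trifluoromethanesulfonate | COCOc1cc(OS(=O)(=O)C(F)(F)F)c([Si](C)(C)C)c(OCOC)c1CC=C(C)C
A9 | alternative 3 | (1R)-3-chloro-1-(3,5-dimethoxyphenyl)propan-1-ol | COc1cc(OC)cc([C@H](O)CCCl)c1
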